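The slowness of the east run's start caught my eye: 4.2 mM of product after 6.5 min, then a steep rise. I read that S-shape as autocatalysis and wrote the rate as a constant times starting material times product.

| setting | east | south-east | north-west |
|---|---|---|---|
| starting material | 100 mM | 200 mM | 650 mM |
| time |  |  | 39 min |

| run | time / min | [product] / mM |
|---|---|---|
| east run | 6.5 | 4.2 |
| east run | 13 | 12.1 |
| east run | 20 | 33.7 |
| east run | 26 | 51.4 |
| east run | 32 | 66.8 |
| east run | 39 | 75.2 |
| south-east run | 6.5 | 10.5 |
| south-east run | 13 | 66.0 |
| south-east run | 20 | 139.3 |
| south-east run | 26 | 160.5 |
| south-east run | 32 | 167.8 |
| south-east run | 39 | 174.0 |

(scatter of a reading: 0.8 mM)

- the power of [starting material] that the first rate follows, about the charge of the east run; measure it at two percent of starting material made into product (one fixed amount of product, the same in the runs compared)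
- product in the north-west run at 39 min, as a share of the starting material charged

- Overall: starting material -> product.
- Constant volume, constant temperature.
- An order is taken over about fifteen percent of the charge, up and down.

That rate integrates in closed form: the logarithm of product over the starting material left climbs in a straight line, with slope equal to the constant times the charge. Between 13 min and 26 min the east readings give 1.57 M⁻¹ min⁻¹, the growth constant.

One over the constant times the charge is the fast rung of the ladder: 6.38 min in the east run and 0.981 min in the north-west run. The slow rung is the tail. In the south-east run the shortfall from the charge fell from 32.2 mM to 26.0 mM between 32 min and 39 min, a reading of 32.7 min for its life, far longer than the north-west growth time. So I placed the north-west flask on the slow rung at 39 min.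

At 39 min the east shortfall was 24.8 mM from a charge of 100 mM, and the south-east one 26.0 mM from a charge of 200 mM. I assumed that the mean, 25.4 mM, carried over to the north-west charge, which gives 96.1%.

The forecast said 94%, lower than my figure, with an order of 0.9; it read the end as “a slow tail with mild inhibition or catalyst decay”.

The north-west flask gave 95.2%, a shortfall of 31.5 mM, and the order came out at 0.79. The steps were these:

    starting material → intermediate (0.02388 min⁻¹)
    intermediate → product (0.02730 min⁻¹)
    starting material → product (0.001032 min⁻¹)
    starting material + product → 2 product (1.848 M⁻¹ min⁻¹)

Both forecast values stand within their margins. The step in which starting material meets product moves the readings by 95 times the scatter, as a root mean square. Put to the south-east run, the growth constant from the east run gives the time from product at a quarter of the charge to product at half of it as ln 3 over the constant times the charge, which is 3.50 min, against 4.02 min in the south-east run.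

The readings were computed from invented constants.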